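**Retrosynthetic overview**
1. Target 33 ⇒ bicyclic alkyne 16 + α-bromo-γ-ylidenebutenolide 31 (hydroboration/Suzuki at the vinyl–butenolide bond, last step).
2. 31 ⇒ polyenyne diol 29 + (E)-2,3-dibromoacrylic acid 27 (Sonogashira/lactonisation); 29 ⇒ cis-diol enol triflate 19 + symmetric C14 tetraene-diyne 25 (two enynols + glyoxal).
3. 16 ⇒ anti-epoxy alcohol 15 by an acid-triggered oxirane → oxolane ring expansion (key step); 15 ⇒ enyne 12 through a bromohydrin.
4. 12 and 19 both ⇒ enol triflate 11 ⇒ isobutyronitrile + (S)-epichlorohydrin + EtLi (the C3 carbinol of both end groups comes from the chiral pool).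
5. Ring order: cyclohexane ring (step 3), then 7-oxabicyclo[2.2.1]heptane (step 7), then butenolide (step 14).

Assumption: enynol 20 is bought as the pure 2E isomer; locants C1–C8 in the Why lines are carotenoid end-group numbers (C1 gem-dimethyl carbon, C3 carbinol carbon, C5 methyl-bearing carbon, C6 chain-bearing carbon).

**Step 1**
Reactants: 1 isobutyronitrile; 2 (S)-epichlorohydrin
Product: 5 (4S)-4-[(tert-butyldimethylsilyl)oxy]-5-chloro-2,2-dimethylpentanenitrile, via lithiated isobutyronitrile 3 (not isolated), via lithium chlorohydrin alkoxide 4 (not isolated)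
Conditions: LiN(i-Pr)2, THF, −78 °C; 2, −78 → −50 °C; then TBSOTf, −78 → 0 °C
Reagents that add atoms: tert-butyldimethylsilyl trifluoromethanesulfonate, CC(C)(C)[Si](C)(C)OS(=O)(=O)C(F)(F)F
Why: SN2 opening of the epoxide at its CH2 terminus by the nitrile anion leaves the C–O stereocentre of 2 untouched, and silylating the cold alkoxide stops it from closing back to an epoxide or adding to the nitrile.

**Step 2**
Reactants: 5 (4S)-4-[(tert-butyldimethylsilyl)oxy]-5-chloro-2,2-dimethylpentanenitrile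
Product: 7 (6S)-6-[(tert-butyldimethylsilyl)oxy]-7-chloro-4,4-dimethylheptan-3-one, via N-lithio ketimine 6 (not isolated)
Conditions: EtLi, Et2O, −78 → 0 °C; then 1 M aq. HCl, THF, 0 °C
Reagents that add atoms: ethyllithium, CC[Li]; water, O
Why: Organolithium addition to the non-enolisable nitrile stops at the N-lithio ketimine, and hydrolysis gives an ethyl ketone whose only enolisable carbon is the one needed for ring closure.

**Step 3**
Reactants: 7 (6S)-6-[(tert-butyldimethylsilyl)oxy]-7-chloro-4,4-dimethylheptan-3-one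
Product: 9 (4R)-4-[(tert-butyldimethylsilyl)oxy]-2,2,6-trimethylcyclohexan-1-one (mixture of C6 epimers), via potassium enolate 8 (not isolated)
Conditions: KN(SiMe3)2, THF, −78 °C; NaI (20 mol %), −78 → 25 °C
Reagents that add atoms: none
Why: Intramolecular enolate C-alkylation in the 6-(enolendo)-exo-tet mode favoured by Baldwin's rules closes the cyclohexanone from the single possible enolate; the new methyl-bearing centre becomes sp2 in step 4 and the carbinol centre is not touched.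

**Step 4**
Reactants: 9 (4R)-4-[(tert-butyldimethylsilyl)oxy]-2,2,6-trimethylcyclohexan-1-one
Product: 11 (4R)-4-[(tert-butyldimethylsilyl)oxy]-2,6,6-trimethylcyclohex-1-en-1-yl trifluoromethanesulfonate, via potassium enolate 10 (not isolated)
Conditions: KN(SiMe3)2, THF, −78 °C; PhNTf2, −78 → 0 °C
Reagents that add atoms: N-phenylbis(trifluoromethanesulfonimide), O=S(=O)(N(c1ccccc1)S(=O)(=O)C(F)(F)F)C(F)(F)F
Why: Enolate O-triflation is regiospecific because only one α-hydrogen exists, giving the tetrasubstituted enol triflate that serves both end groups.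

**Step 5**
Reactants: 11 (4R)-4-[(tert-butyldimethylsilyl)oxy]-2,6,6-trimethylcyclohex-1-en-1-yl trifluoromethanesulfonate
Product: 12 tert-butyl{[(1R)-4-ethynyl-3,5,5-trimethylcyclohex-3-en-1-yl]oxy}dimethylsilane
Conditions: HC≡CMgBr, ZnBr2, THF, 0 °C; then 11, Pd(PPh3)4 (5 mol %), 50 °C
Reagents that add atoms: ethynylmagnesium bromide, C#C[Mg]Br
Why: Negishi coupling of ethynylzinc bromide with the enol triflate installs C7–C8 as a terminal alkyne without affecting the stereocentre.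

**Step 6**
Reactants: 12 tert-butyl{[(1R)-4-ethynyl-3,5,5-trimethylcyclohex-3-en-1-yl]oxy}dimethylsilane
Product: 15 (1R,3S,6R)-6-ethynyl-1,5,5-trimethyl-7-oxabicyclo[4.1.0]heptan-3-ol, via bromohydrin 13 (not isolated), via silyl epoxide 14 (not isolated)
Conditions: NBS, THF/H2O (4:1), 0 °C, dark; extractive work-up; then Bu4NF, THF, 0 → 25 °C; chromatography removes any syn isomer
Reagents that add atoms: water, O
Why: Proposed new method: bromohydrin-route anti-epoxidation of a tetrasubstituted conjugated enyne (closest known reaction: halohydrin formation and base closure as the stereocomplement of peracid epoxidation of cyclohexenes, not shown for 1,3-enynes, whose bromonium chemistry is known mainly as 1,4-bromofunctionalisation to bromoallenes), in which the bromonium ion should form on the face syn to the equatorial silyloxy group and anti to the pseudoaxial C1 methyl (the face a peracid also takes), water opens it trans-diaxially at C5, which carries positive charge better than the propargylic C6, so the C5–O bond is made anti to the C3 oxygen, and fluoride then closes the bromohydrin with inversion at C6 (no β-hydrogen is available for elimination) and removes the silyl group, setting C5 and C6 of the anti-epoxy alcohol.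

**Step 7**
Reactants: 15 (1R,3S,6R)-6-ethynyl-1,5,5-trimethyl-7-oxabicyclo[4.1.0]heptan-3-ol
Product: 16 (1S,2R,4S)-1-ethynyl-2,6,6-trimethyl-7-oxabicyclo[2.2.1]heptan-2-ol
Conditions: camphor-10-sulfonic acid (10 mol %), CH2Cl2, 0 °C
Reagents that add atoms: none
Why: Acid-triggered oxirane → oxolane ring expansion in which the C3 hydroxyl attacks the activated epoxide transannularly at C6 from the face opposite the epoxide oxygen (inversion at C6, retention at C3 and C5, C5 hydroxyl endo), as in the known 5,6-epoxide → 3,6-epoxide rearrangement of 3-hydroxy-5,6-epoxy carotenoid end groups; the alkynyl group disfavours ionisation at C6 and excludes furanoid rearrangement, and a syn-epoxide cannot cyclise.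

**Step 8**
Reactants: 11 (4R)-4-[(tert-butyldimethylsilyl)oxy]-2,6,6-trimethylcyclohex-1-en-1-yl trifluoromethanesulfonate
Product: 17 (4S)-4-[(tert-butyldimethylsilyl)oxy]-2,6,6-trimethyl-3-oxocyclohex-1-en-1-yl trifluoromethanesulfonate
Conditions: Rh2(C6H10NO)4 (dirhodium tetracaprolactamate, 1 mol %), t-BuOOH (5 equiv, in decane), NaHCO3, CH2Cl2, 25 °C
Reagents that add atoms: tert-butyl hydroperoxide, CC(C)(C)OO
Why: Radical allylic C–H oxidation (dirhodium caprolactamate/t-BuOOH) at the ring CH2 next to the enol triflate gives the vinylogous acyl triflate, because hydrogen abstraction by tert-butylperoxyl tolerates electron-poor alkenes and prefers the ring CH2 over the methyl group; the stereocentre is untouched.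

**Step 9**
Reactants: 17 (4S)-4-[(tert-butyldimethylsilyl)oxy]-2,6,6-trimethyl-3-oxocyclohex-1-en-1-yl trifluoromethanesulfonate
Product: 19 (3R,4S)-3,4-dihydroxy-2,6,6-trimethylcyclohex-1-en-1-yl trifluoromethanesulfonate, via mono-silyl cis-diol 18 (not isolated)
Conditions: LiBH(s-Bu)3, THF, −78 °C; AcOH, −78 °C; then 48% aq. HF, MeCN, 0 → 25 °C
Reagents that add atoms: none
Why: 1,2-Reduction by a bulky hydride from the equatorial direction gives the pseudoaxial C4 alcohol cis to the C3 silyloxy group (as bulky hydrides do with 2-alkoxycyclohexanones), the cold protic quench prevents fragmentation of the alkoxide, and HF then frees the cis-diol.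

**Step 10**
Reactants: 20 (2E)-3-methylpent-2-en-4-yn-1-ol
Product: 21 [(2E)-3-methylpent-2-en-4-yn-1-yl]triphenylphosphonium bromide
Conditions: PPh3·HBr, MeOH, 0 → 25 °C
Reagents that add atoms: triphenylphosphine hydrobromide, Br.c1ccc(cc1)P(c1ccccc1)c1ccccc1
Why: Acid-mediated substitution of the primary allylic alcohol by PPh3 is the standard route to allylic Wittig salts in polyene synthesis and keeps the 2E geometry.

**Step 11**
Reactants: 21 [(2E)-3-methylpent-2-en-4-yn-1-yl]triphenylphosphonium bromide; 22 glyoxal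
Product: 25 (3E,5E,7E,9E)-3,10-dimethyldodeca-3,5,7,9-tetraene-1,11-diyne, via phosphorus ylide 23 (not isolated), via dienynal 24 (not isolated)
Conditions: 21 (2.1 equiv), NaOMe, MeOH/CH2Cl2, −20 °C; glyoxal (40% in H2O), −20 → 25 °C; then I2 (2 mol %), hexane, daylight
Reagents that add atoms: none
Why: Twofold Wittig olefination of glyoxal builds the symmetric C14 chain (C7–C18) in one operation, and iodine-catalysed equilibration converts the E/Z mixture at the two new double bonds to the all-E isomer.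

**Step 12**
Reactants: 26 propiolic acid
Product: 27 (2E)-2,3-dibromoprop-2-enoic acid
Conditions: Br2, CHCl3, 0 → 25 °C, dark
Reagents that add atoms: bromine, BrBr
Why: Anti addition of bromine to the alkyne gives the E-dibromide, in which the C3 bromine is cis to the carboxyl group as needed for lactonisation.

**Step 13**
Reactants: 25 (3E,5E,7E,9E)-3,10-dimethyldodeca-3,5,7,9-tetraene-1,11-diyne; 19 (3R,4S)-3,4-dihydroxy-2,6,6-trimethylcyclohex-1-en-1-yl trifluoromethanesulfonate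
Product: 29 (1S,2R)-4-[(1E,3E,5E,7E,9E)-3,10-dimethyldodeca-1,3,5,7,9-pentaen-11-yn-1-yl]-3,5,5-trimethylcyclohex-3-ene-1,2-diol, via alkenylborane 28 (not isolated)
Conditions: 25 (3 equiv), [(CH3)2CHCH(CH3)]2BH (from BH3·THF and 2-methylbut-2-ene, 1.1 equiv), THF, 0 °C; then 19, Pd(PPh3)4 (5 mol %), 3 M aq. K3PO4, THF, 25 °C, dark
Reagents that add atoms: none
Why: Syn anti-Markovnikov hydroboration of one terminal alkyne of the excess symmetric diyne gives the E-alkenylborane, and Suzuki–Miyaura coupling with the enol triflate forms the C6–C7 bond with the 7E geometry while tolerating the free diol.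

**Step 14**
Reactants: 29 (1S,2R)-4-[(1E,3E,5E,7E,9E)-3,10-dimethyldodeca-1,3,5,7,9-pentaen-11-yn-1-yl]-3,5,5-trimethylcyclohex-3-ene-1,2-diol; 27 (2E)-2,3-dibromoprop-2-enoic acid
Product: 31 (5Z)-3-bromo-5-[(2E,4E,6E,8E,10E)-11-[(3R,4S)-3,4-dihydroxy-2,6,6-trimethylcyclohex-1-en-1-yl]-2,9-dimethylundeca-2,4,6,8,10-pentaen-1-ylidene]furan-2(5H)-one, via bromo enynoic acid 30 (not isolated)
Conditions: PdCl2(PPh3)2 (5 mol %), CuI (10 mol %), Et3N, MeCN, 25 °C, dark
Reagents that add atoms: none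
Why: Tandem Sonogashira coupling at the more electrophilic C3–Br and 5-exo-dig lactonisation of the cis carboxylate onto the alkyne gives the Z-γ-ylidenebutenolide and keeps the α-bromine for the last coupling.

**Step 15**
Reactants: 16 (1S,2R,4S)-1-ethynyl-2,6,6-trimethyl-7-oxabicyclo[2.2.1]heptan-2-ol; 31 (5Z)-3-bromo-5-[(2E,4E,6E,8E,10E)-11-[(3R,4S)-3,4-dihydroxy-2,6,6-trimethylcyclohex-1-en-1-yl]-2,9-dimethylundeca-2,4,6,8,10-pentaen-1-ylidene]furan-2(5H)-one
Product: 33 (5Z)-3-[(E)-2-[(1R,2R,4S)-2-hydroxy-2,6,6-trimethyl-7-oxabicyclo[2.2.1]heptan-1-yl]ethenyl]-5-[(2E,4E,6E,8E,10E)-11-[(3R,4S)-3,4-dihydroxy-2,6,6-trimethylcyclohex-1-en-1-yl]-2,9-dimethylundeca-2,4,6,8,10-pentaen-1-ylidene]furan-2(5H)-one (target), via alkenylborane 32 (not isolated)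
Conditions: (c-C6H11)2BH (from BH3·SMe2 and cyclohexene, 1.1 equiv), THF, 0 °C; then 31, PdCl2(dppf) (5 mol %), AsPh3, Cs2CO3, DMF/THF/H2O, 25 °C, dark
Reagents that add atoms: none
Why: Syn hydroboration of the hindered terminal alkyne and Suzuki–Miyaura coupling with the α-bromobutenolide form the last C–C bond as the E-alkene and give the unprotected target directly, with no stereocentre touched.

**Compound list**
1 | isobutyronitrile | CC(C)C#N | starting material
2 | (S)-epichlorohydrin [(2S)-2-(chloromethyl)oxirane] | ClC[C@@H]1CO1 | starting material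
3 | 2-lithio-2-methylpropanenitrile | [Li]C(C)(C)C#N | intermediate
4 | lithium (2S)-1-chloro-4-cyano-4-methylpentan-2-olate | N#CC(C)(C)C[C@H](O[Li])CCl | intermediate
5 | (4S)-4-[(tert-butyldimethylsilyl)oxy]-5-chloro-2,2-dimethylpentanenitrile | N#CC(C)(C)C[C@H](O[Si](C)(C)C(C)(C)C)CCl | intermediate
6 | lithium [(6S)-6-[(tert-butyldimethylsilyl)oxy]-7-chloro-4,4-dimethylheptan-3-ylidene]azanide | CCC(=N[Li])C(C)(C)C[C@H](O[Si](C)(C)C(C)(C)C)CCl | intermediate
7 | (6S)-6-[(tert-butyldimethylsilyl)oxy]-7-chloro-4,4-dimethylheptan-3-one | CCC(=O)C(C)(C)C[C@H](O[Si](C)(C)C(C)(C)C)CCl | intermediate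
8 | potassium (6S)-6-[(tert-butyldimethylsilyl)oxy]-7-chloro-4,4-dimethylhept-2-en-3-olate | CC=C(O[K])C(C)(C)C[C@H](O[Si](C)(C)C(C)(C)C)CCl | intermediate
9 | (4R)-4-[(tert-butyldimethylsilyl)oxy]-2,2,6-trimethylcyclohexan-1-one (C6 epimers) | O=C1C(C)(C)C[C@H](O[Si](C)(C)C(C)(C)C)CC1C | intermediate
10 | potassium (4R)-4-[(tert-butyldimethylsilyl)oxy]-2,6,6-trimethylcyclohex-1-en-1-olate | CC1=C(O[K])C(C)(C)C[C@H](O[Si](C)(C)C(C)(C)C)C1 | intermediate
11 | (4R)-4-[(tert-butyldimethylsilyl)oxy]-2,6,6-trimethylcyclohex-1-en-1-yl trifluoromethanesulfonate | CC1=C(OS(=O)(=O)C(F)(F)F)C(C)(C)C[C@H](O[Si](C)(C)C(C)(C)C)C1 | intermediate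
12 | tert-butyl{[(1R)-4-ethynyl-3,5,5-trimethylcyclohex-3-en-1-yl]oxy}dimethylsilane | CC1=C(C#C)C(C)(C)C[C@H](O[Si](C)(C)C(C)(C)C)C1 | intermediate
13 | (1R,2S,5S)-2-bromo-5-[(tert-butyldimethylsilyl)oxy]-2-ethynyl-1,3,3-trimethylcyclohexan-1-ol | C#C[C@]1(Br)[C@](C)(O)C[C@@H](O[Si](C)(C)C(C)(C)C)CC1(C)C | intermediate
14 | tert-butyl{[(1R,3S,6R)-6-ethynyl-1,5,5-trimethyl-7-oxabicyclo[4.1.0]heptan-3-yl]oxy}dimethylsilane | C#C[C@@]12O[C@]1(C)C[C@@H](O[Si](C)(C)C(C)(C)C)CC2(C)C | intermediate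
15 | (1R,3S,6R)-6-ethynyl-1,5,5-trimethyl-7-oxabicyclo[4.1.0]heptan-3-ol | C#C[C@@]12O[C@]1(C)C[C@@H](O)CC2(C)C | intermediate
16 | (1S,2R,4S)-1-ethynyl-2,6,6-trimethyl-7-oxabicyclo[2.2.1]heptan-2-ol | C#C[C@@]12O[C@@H](CC1(C)C)C[C@@]2(C)O | intermediate
17 | (4S)-4-[(tert-butyldimethylsilyl)oxy]-2,6,6-trimethyl-3-oxocyclohex-1-en-1-yl trifluoromethanesulfonate | CC1=C(OS(=O)(=O)C(F)(F)F)C(C)(C)C[C@H](O[Si](C)(C)C(C)(C)C)C1=O | intermediate
18 | (3R,4S)-4-[(tert-butyldimethylsilyl)oxy]-3-hydroxy-2,6,6-trimethylcyclohex-1-en-1-yl trifluoromethanesulfonate | CC1=C(OS(=O)(=O)C(F)(F)F)C(C)(C)C[C@H](O[Si](C)(C)C(C)(C)C)[C@@H]1O | intermediate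
19 | (3R,4S)-3,4-dihydroxy-2,6,6-trimethylcyclohex-1-en-1-yl trifluoromethanesulfonate | CC1=C(OS(=O)(=O)C(F)(F)F)C(C)(C)C[C@H](O)[C@@H]1O | intermediate
20 | (2E)-3-methylpent-2-en-4-yn-1-ol | C#C/C(C)=C/CO | starting material
21 | [(2E)-3-methylpent-2-en-4-yn-1-yl]triphenylphosphonium bromide | C#C/C(C)=C/C[P+](c1ccccc1)(c1ccccc1)c1ccccc1.[Br-] | intermediate
22 | glyoxal | O=CC=O | starting material
23 | [(2E)-3-methylpent-2-en-4-yn-1-ylidene]triphenylphosphorane | C#C/C(C)=C/C=P(c1ccccc1)(c1ccccc1)c1ccccc1 | intermediate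
24 | (4E)-5-methylhepta-2,4-dien-6-ynal (2E/2Z mixture) | C#C/C(C)=C/C=CC=O | intermediate
25 | (3E,5E,7E,9E)-3,10-dimethyldodeca-3,5,7,9-tetraene-1,11-diyne | C#C/C(C)=C/C=C/C=C/C=C(C)/C#C | intermediate
26 | propiolic acid | C#CC(=O)O | starting material
27 | (2E)-2,3-dibromoprop-2-enoic acid | Br/C=C(/Br)C(=O)O | intermediate
28 | [(1E,3E,5E,7E,9E)-3,10-dimethyldodeca-1,3,5,7,9-pentaen-11-yn-1-yl]bis(3-methylbutan-2-yl)borane | C#C/C(C)=C/C=C/C=C/C=C(C)/C=C/B(C(C)C(C)C)C(C)C(C)C | intermediate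
29 | (1S,2R)-4-[(1E,3E,5E,7E,9E)-3,10-dimethyldodeca-1,3,5,7,9-pentaen-11-yn-1-yl]-3,5,5-trimethylcyclohex-3-ene-1,2-diol | CC1=C(/C=C/C(C)=C/C=C/C=C/C=C(C)/C#C)C(C)(C)C[C@H](O)[C@@H]1O | intermediate
30 | (2E,6E,8E,10E,12E,14E)-2-bromo-15-[(3R,4S)-3,4-dihydroxy-2,6,6-trimethylcyclohex-1-en-1-yl]-6,13-dimethylpentadeca-2,6,8,10,12,14-hexaen-4-ynoic acid (triethylammonium salt in the flask) | CC1=C(/C=C/C(C)=C/C=C/C=C/C=C(C)/C#C/C=C(/Br)C(=O)O)C(C)(C)C[C@H](O)[C@@H]1O | intermediate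
31 | (5Z)-3-bromo-5-[(2E,4E,6E,8E,10E)-11-[(3R,4S)-3,4-dihydroxy-2,6,6-trimethylcyclohex-1-en-1-yl]-2,9-dimethylundeca-2,4,6,8,10-pentaen-1-ylidene]furan-2(5H)-one | CC1=C(/C=C/C(C)=C/C=C/C=C/C=C(C)/C=C2C=C(Br)C(=O)O/2)C(C)(C)C[C@H](O)[C@@H]1O | intermediate
32 | dicyclohexyl{(E)-2-[(1R,2R,4S)-2-hydroxy-2,6,6-trimethyl-7-oxabicyclo[2.2.1]heptan-1-yl]ethenyl}borane | C1CCCCC1B(C1CCCCC1)/C=C/[C@@]12O[C@@H](CC1(C)C)C[C@@]2(C)O | intermediate
33 | (5Z)-3-[(E)-2-[(1R,2R,4S)-2-hydroxy-2,6,6-trimethyl-7-oxabicyclo[2.2.1]heptan-1-yl]ethenyl]-5-[(2E,4E,6E,8E,10E)-11-[(3R,4S)-3,4-dihydroxy-2,6,6-trimethylcyclohex-1-en-1-yl]-2,9-dimethylundeca-2,4,6,8,10-pentaen-1-ylidene]furan-2(5H)-one | CC1=C(/C=C/C(C)=C/C=C/C=C/C=C(C)/C=C2C=C(/C=C/[C@@]34O[C@@H](CC3(C)C)C[C@@]4(C)O)C(=O)O/2)C(C)(C)C[C@H](O)[C@@H]1O | target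

**Totals and risks**
Total step count: 15. Longest linear sequence: 9 steps (1, 2, 3, 4, 8, 9, 13, 14, 15).

Most likely to fail, first: step 8. Allylic oxidation has not been secured on an enol triflate, and the vinylogous acyl triflate 17 may hydrolyse or over-oxidise. The fallback sets out from ketone 9 and brings in the C4 oxygen by tethered oxa-Michael addition instead of C–H oxidation. IBX dehydrogenation gives (4S)-4-[(tert-butyldimethylsilyl)oxy]-2,6,6-trimethylcyclohex-2-en-1-one F1, and Bu4NF gives (4S)-4-hydroxy-2,6,6-trimethylcyclohex-2-en-1-one F2. PhB(OH)2 with an amine catalyst delivers oxygen to C4 from the boronic hemiester on the face of the C3 oxygen, giving the cis-fused phenylboronate of (4S,5R)-4,5-dihydroxy-2,2,6-trimethylcyclohexan-1-one F3. H2O2/NaHCO3 frees (4S,5R)-4,5-dihydroxy-2,2,6-trimethylcyclohexan-1-one F4, and 2-methoxypropene/PPTS gives its acetonide F5. KN(SiMe3)2/PhNTf2 gives the acetonide of (3R,4S)-3,4-dihydroxy-2,6,6-trimethylcyclohex-1-en-1-yl trifluoromethanesulfonate F6, and aqueous AcOH returns to the route at 19.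

Second: step 6, the proposed new step. The bromonium ion may form on the wrong face, or the enyne may react 1,4. The fallback uses known chemistry only and sets out from triflate 11. Carbonylation (Pd(OAc)2, dppp, CO, MeOH, Et3N) gives methyl (4R)-4-[(tert-butyldimethylsilyl)oxy]-2,6,6-trimethylcyclohex-1-ene-1-carboxylate F7, and i-Bu2AlH gives [(4R)-4-[(tert-butyldimethylsilyl)oxy]-2,6,6-trimethylcyclohex-1-en-1-yl]methanol F8. Reagent-controlled Sharpless epoxidation (Ti(OiPr)4, D-(−)-diethyl tartrate, t-BuOOH) gives the anti-epoxide [(1R,4S,6R)-4-[(tert-butyldimethylsilyl)oxy]-2,2,6-trimethyl-7-oxabicyclo[4.1.0]heptan-1-yl]methanol F9; the tartrate choice follows from my own facial analysis and should be confirmed on the first run. Dess–Martin oxidation gives (1S,4S,6R)-4-[(tert-butyldimethylsilyl)oxy]-2,2,6-trimethyl-7-oxabicyclo[4.1.0]heptane-1-carbaldehyde F10. Ohira–Bestmann homologation (dimethyl (1-diazo-2-oxopropyl)phosphonate, K2CO3, MeOH) returns to the route at silyl epoxide 14, which Bu4NF converts to 15.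

Third: step 3. Enolate O-alkylation to a dihydropyran, or elimination of HCl, could compete with the C-alkylation. The fallback sets out from ketone 7 and uses an azaenolate, which alkylates only at carbon. Me2NNH2 with catalytic AcOH gives (6S)-6-[(tert-butyldimethylsilyl)oxy]-7-chloro-4,4-dimethylheptan-3-one N,N-dimethylhydrazone F11. LiN(i-Pr)2 with NaI in THF cyclises it to (4R)-4-[(tert-butyldimethylsilyl)oxy]-2,2,6-trimethylcyclohexan-1-one N,N-dimethylhydrazone F12, and aqueous oxalic acid returns to the route at 9.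

**Further compounds**
F1 | step 8 | (4S)-4-[(tert-butyldimethylsilyl)oxy]-2,6,6-trimethylcyclohex-2-en-1-one | CC1=C[C@@H](O[Si](C)(C)C(C)(C)C)CC(C)(C)C1=O
F2 | step 8 | (4S)-4-hydroxy-2,6,6-trimethylcyclohex-2-en-1-one | CC1=C[C@@H](O)CC(C)(C)C1=O
F3 | step 8 | cis-fused phenylboronate of (4S,5R)-4,5-dihydroxy-2,2,6-trimethylcyclohexan-1-one | CC1C(=O)C(C)(C)C[C@@H]2OB(c3ccccc3)O[C@H]12
F4 | step 8 | (4S,5R)-4,5-dihydroxy-2,2,6-trimethylcyclohexan-1-one | CC1C(=O)C(C)(C)C[C@H](O)[C@@H]1O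
F5 | step 8 | acetonide of (4S,5R)-4,5-dihydroxy-2,2,6-trimethylcyclohexan-1-one | CC1C(=O)C(C)(C)C[C@@H]2OC(C)(C)O[C@H]12
F6 | step 8 | acetonide of (3R,4S)-3,4-dihydroxy-2,6,6-trimethylcyclohex-1-en-1-yl trifluoromethanesulfonate | CC1=C(OS(=O)(=O)C(F)(F)F)C(C)(C)C[C@@H]2OC(C)(C)O[C@H]12
F7 | step 6 | methyl (4R)-4-[(tert-butyldimethylsilyl)oxy]-2,6,6-trimethylcyclohex-1-ene-1-carboxylate | CC1=C(C(=O)OC)C(C)(C)C[C@H](O[Si](C)(C)C(C)(C)C)C1
F8 | step 6 | [(4R)-4-[(tert-butyldimethylsilyl)oxy]-2,6,6-trimethylcyclohex-1-en-1-yl]methanol | CC1=C(CO)C(C)(C)C[C@H](O[Si](C)(C)C(C)(C)C)C1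
F9 | step 6 | [(1R,4S,6R)-4-[(tert-butyldimethylsilyl)oxy]-2,2,6-trimethyl-7-oxabicyclo[4.1.0]heptan-1-yl]methanol | OC[C@@]12O[C@]1(C)C[C@@H](O[Si](C)(C)C(C)(C)C)CC2(C)C
F10 | step 6 | (1S,4S,6R)-4-[(tert-butyldimethylsilyl)oxy]-2,2,6-trimethyl-7-oxabicyclo[4.1.0]heptane-1-carbaldehyde | O=C[C@@]12O[C@]1(C)C[C@@H](O[Si](C)(C)C(C)(C)C)CC2(C)C
F11 | step 3 | (6S)-6-[(tert-butyldimethylsilyl)oxy]-7-chloro-4,4-dimethylheptan-3-one N,N-dimethylhydrazone | CCC(=NN(C)C)C(C)(C)C[C@H](O[Si](C)(C)C(C)(C)C)CCl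
F12 | step 3 | (4R)-4-[(tert-butyldimethylsilyl)oxy]-2,2,6-trimethylcyclohexan-1-one N,N-dimethylhydrazone | CN(C)N=C1C(C)(C)C[C@H](O[Si](C)(C)C(C)(C)C)CC1C
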